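Late in a run, the step from target to isomer of the product turns one molecule into one molecule, so its end ratio has no concentration in it (thermodynamic control). Let s be the share of target in target plus isomer, the selectivity between the two. Any pull of concentration on s belongs to the way to that end, so we turn the question round: what would the readings have to show for s to differ by more than the margin across the flasks dawn, dusk and midnight after 30 h?

| flask | substrate | partner | remark | time |
|---|---|---|---|---|
| maple | 0.073 M | 0.70 equiv | run made earlier |  |
| oak | 0.20 M | 0.70 equiv | run made earlier |  |
| dawn | 0.060 M | 0.700 equiv |  | 30 h |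
| dusk | 0.10 M | 0.700 equiv |  | 30 h |
| midnight | 0.15 M | 0.700 equiv |  | 30 h |

| run | time / h | target / % | isomer of the product / % |
|---|---|---|---|
| maple | 2.00 | 0 | 0.3 |
| maple | 5.00 | 1.1 | 0.8 |
| maple | 10.0 | 2.4 | 2.2 |
| maple | 15.0 | 3.8 | 4.1 |
| oak | 2.00 | 0.6 | 0.7 |
| oak | 5.00 | 2.5 | 1.9 |
| oak | 10.0 | 4.0 | 3.5 |
| oak | 15.0 | 5.4 | 6.4 |

(each reading ± 0.3 percentage points)

- what was read earlier has a scatter of 0.3 percentage points, one standard deviation
- reactions considered so far: substrate + partner <-> intermediate; intermediate <-> target + by-product; target <-> isomer of the product
- "hardly changes" means that all values lie within two and a half points (for a concentration: within two and a half percent of the largest)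

1. share of target in all that became target or isomer of the product for dawn, dusk, midnight, in this order
2. how that number moves from the first to the last of them (rises all the way / hardly changes / falls all the way / falls, then rises / rises, then falls)

Maple minus oak, the share s differs after 5.00 h, 10.0 h and 15.0 h by

1.1 percentage points, −1.2 points, 2.3 points.

These gaps change sign, so what we read from them is a rough reading inside the scatter. We average them and divide by the logarithm of the concentration ratio, which gives the concentration slope g, the points of s lost per factor e in concentration:

g = 0.75 points

For another outcome, the row would have to spread by more than 2.50 points, which from dawn to midnight, on a straight line in the logarithm of concentration, needs a slope of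

2.7 points

The reading g is smaller than that, and as a rough estimate, with c the substrate charged, it gives a spread from dawn to midnight of

g ln(c(midnight)/c(dawn)) = 0.68 points

For the level, take r, isomer over target, with both runs added. It stands at 0.750 after 5.00 h and 1.14 after 15.0 h. Carried on in a straight line to 30 h, it gives

r = 1.73, so s = 36.7 %

The forecast, at 37 %, 37 % and 37 % (hardly changes), holds that the split “depends on time alone”.

The flasks dawn, dusk and midnight give 37.5 %, 37.1 % and 36.8 %, so the row hardly changes, and dawn stands 0.7 points above midnight.

    substrate + partner ⇌ intermediate (K = 7.19 L mol⁻¹, k = 6.28 × 10⁻⁴ L mol⁻¹ s⁻¹)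
    intermediate ⇌ target + by-product (K = 0.0931 M, k = 8.02 × 10⁻⁶ s⁻¹)
    target ⇌ isomer of the product (K = 2.30, k = 5.89 × 10⁻⁵ s⁻¹)

In dawn, target and isomer of the product relax by their own step with a half-life of 2.28 h, both ways together, which is shorter than the 30 h of the run. We use g once more, on dusk, starting from dawn:

s = 37.5 % − g ln(c(dusk)/c(dawn)) = 37.1 %

Dusk itself stands at 37.1 %.

The numbers in the tables were computed from invented constants; scatter was added.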